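Which set-up delivers the most product, idle adduct counted in, from the same charge of substrate?

| setting | Sunday's | Friday's | Wednesday's | Saturday's |
|---|---|---|---|---|
| substrate | 0.050 M | 0.050 M | 0.050 M | 0.050 M |
| remark | one stirred flow tank at steady state, fed with the mixture as stated, mean residence time 5.00 min | a closed flask charged with all of it at once and left for 1.0 min | plug flow through a tube for 1.0 min, no back-mixing | one stirred flow tank at steady state, fed with the mixture as stated, mean residence time 1.0 min |
| time |  | 1.0 min | 1.0 min |  |

    substrate → intermediate A (k1 = 0.0289 s⁻¹)
    intermediate A → product (k2 = 0.0149 s⁻¹)
    intermediate A → intermediate B (k3 = 0.0136 s⁻¹)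
    intermediate A ⇌ intermediate C (K4 = 2.1, k4 = 0.101 s⁻¹)
    intermediate B ⇌ intermediate D (K5 = 0.835, k5 = 0.0251 s⁻¹)
    intermediate D ⇌ intermediate E (K6 = 2.12, k6 = 0.00858 s⁻¹)
    substrate ⇌ dormant form (K7 = 1.6, k7 = 0.0435 s⁻¹)
    substrate + product ⇌ idle adduct, settled at all times (K8 = 657 L mol⁻¹)

* the set-up with the highest amount of product at the outlet or at the end, in percent of the substrate put in ("none" if the first two lie within 2 percentage points) (Sunday's / Friday's / Wednesday's / Saturday's / none)
* amount of product at the outlet or at the end, in percent of the substrate put in, Sunday's
* amount of product at the outlet or at the end, in percent of the substrate put in, Friday's
* amount of product at the outlet or at the end, in percent of the substrate put in, Wednesday's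
* amount of product at the outlet or at the end, in percent of the substrate put in, Saturday's

- a species is counted by the substrate in it: one idle adduct counts as two
- amounts and yields of product count idle adduct too
- the stated concentrations are those of everything mixed, before any reaction; amounts are the same in each set-up
- in an amount of product, one idle adduct counts as one product
- run time (Friday's): 1.0 min

**Substrate balance.** The substrate, the limiting reagent here, is the one species charged. In a stirred tank its feed, the adduct apart, leaves as free substrate, as dormant form, or through the step to intermediate A. Per free substrate these streams make a load, which in Sunday's tank is 11.1. The adduct adds one term: of its two substrates, one has passed the step to intermediate A and stands in the load already, and the other has not, so the feed concentration equals load times [substrate] plus [idle adduct].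

**Tank gain.** Counted product arises from intermediate A, and adduct formation merely moves it between forms. Its outlet level is therefore [intermediate A] times the rate constant of the step to product times residence time. Intermediate A is fed from substrate and lost by its two onward steps, by washout and by net exchange with intermediate C. In Sunday's tank this gives 3.37 for the tank gain, counted product at the outlet per free substrate in the tank.

**Two extremes.** With no adduct, Sunday's yield is gain over load, 30.3%. With every product bound, it is gain over load plus gain, 23.3%, which is less than the free case. The bound share of product runs between these two cases, so Sunday's tank lies between them. The tight case leaves [substrate] at 0.00346 M, which gives a bound share of 0.694. This hand reckoning then puts Sunday's yield at 25.1%, nearer the tight end. It gives no number for Friday's flask or Wednesday's tube.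

**The forecast.** The forecast names Sunday's, with 25% for Sunday's, 9.9% for Friday's, 9.9% for Wednesday's and 9% for Saturday's. Its ground for the pair: “Friday's closed flask and Wednesday's tube are the same ideal batch problem, so they share one answer.”

**The result.** The simulation gives Sunday's as best, at 25.0%, against 9.85% for Friday's, 9.85% for Wednesday's and 8.97% for Saturday's. Sunday's tank holds [substrate] at 0.00371 M, so its counted product per free substrate reads 3.37, beside the tank gain of 3.37. In Saturday's tank, with residence time 1.0 min, the gain is 0.363 and the load 3.73. Its extremes are therefore 8.87% and 9.73%, and Saturday's yield stands at 8.97%.

The rate constants belong to no real substance; the run is a simulation.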